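**Plan**

- Retrosynthesis: the two indole N–H bonds are masked as N-tosyl, the C5–acetyl bond is cut next, then the pyrrole bonds N1–C5 and C2–C3, then the aminomethylene C=C, and last the ketone-to-indole C3 bond.
- Enabling feature: N1 and C2 with its methyl ester are a glycine methyl ester; C3, C4 and C5 with both indol-3-yl groups are the aminomethylenated 1,2-bis(indol-3-yl)ethanone, whose ketone carbon becomes C3 and whose aminomethylene carbon becomes C5.
- Forward: indole and indole-3-acetic acid are N-tosylated and joined by Friedel–Crafts acylation; the methylene is aminomethylenated; the pyrrole (the only ring built) closes with glycine methyl ester; C5 is acetylated; both tosyl groups are removed.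
- Strengthening: alkoxide would strip the sulfonyl groups, and a deprotonated 3-acylindole would no longer accept the glycinate carbon. The enaminone oxygen is therefore exchanged for chloride with POCl3 in the same flask, and the ring is closed with NaH in DMF.
- Stereochemistry: the target has no stereocentre; the enaminone geometry disappears in the aromatic ring.

Key step: step 5

Remark on the chemistry: pyrrole numbering is N1, C2 (CO2Me), C3 and C4 (indol-3-yl), C5 (acetyl). The double-bond geometries of the transient compounds 10 and 11 are not assigned and do not matter.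

**Step 1**
Reactants: 1 indole
Product: 2 1-tosylindole
Conditions: NaH, DMF, 0 °C; TsCl, 0 °C → rt
Reagents that add atoms: p-toluenesulfonyl chloride, Cc1ccc(cc1)S(=O)(=O)Cl
Why: the sodium indolide should attack the sulfonyl chloride at sulfur (N-sulfonylation), giving the N-protected, C3-directing indole needed for the acylation.

**Step 2**
Reactants: 3 indole-3-acetic acid
Product: 4 2-(1-tosylindol-3-yl)acetic acid
Conditions: n-BuLi (2.1 equiv), THF, −78 °C; TsCl, −78 °C → rt; aq. HCl work-up
Reagents that add atoms: p-toluenesulfonyl chloride, Cc1ccc(cc1)S(=O)(=O)Cl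
Why: in the carboxylate/indolide dianion the indolide nitrogen is by far the better nucleophile, so N-sulfonylation should occur without ester protection of the acid.

**Step 3**
Reactants: 4 2-(1-tosylindol-3-yl)acetic acid; 2 1-tosylindole
Product: 6 1,2-bis(1-tosylindol-3-yl)ethanone, via 2-(1-tosylindol-3-yl)acetyl chloride 5 (not isolated)
Conditions: (COCl)2, cat. DMF, CH2Cl2, 0 °C → rt, evaporate; then AlCl3, CH2Cl2, 0 °C, add 2, → rt
Reagents that add atoms: oxalyl chloride, O=C(Cl)C(=O)Cl (supplies the chlorine of 5; none of its atoms remain in 6)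
Why: Friedel–Crafts acylation of 1-sulfonylindoles with an acid chloride and AlCl3 is reliably C3-selective, because the sulfonyl group blocks nitrogen and tempers the ring without moving the site of attack.

**Step 4**
Reactants: 6 1,2-bis(1-tosylindol-3-yl)ethanone; 7 N,N-dimethylformamide dimethyl acetal
Product: 8 (E)-3-(dimethylamino)-1,2-bis(1-tosylindol-3-yl)prop-2-en-1-one
Conditions: 7 (3 equiv), toluene, 100 °C
Reagents that add atoms: none
Why: the methylene flanked by the ketone and an indolyl group is acidic enough to condense with the amide acetal (aminomethylenation to an enaminone), and the tosyl groups prevent N-methylation of the indoles by the acetal.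

**Step 5**
Reactants: 8 (E)-3-(dimethylamino)-1,2-bis(1-tosylindol-3-yl)prop-2-en-1-one; 9 glycine methyl ester hydrochloride
Product: 12 methyl 3,4-bis(1-tosylindol-3-yl)-1H-pyrrole-2-carboxylate, via chloropropeniminium dichlorophosphate 10 (not isolated), via methyl N-(3-chloroallylidene)glycinate 11 (not isolated)
Conditions: POCl3, CH2Cl2, 40 °C, evaporate; then 9, NaH, DMF, 0 °C → 70 °C
Reagents that add atoms: phosphoryl chloride, O=P(Cl)(Cl)Cl (supplies the chlorine of 10 and 11 and the counter-ion of 10; none of its atoms remain in 12)
Why: POCl3 O-phosphorylates the vinylogous amide and chloride replaces the phosphate, so the former ketone carbon of 8 becomes the chlorine-bearing end of salt 10; free glycine methyl ester then adds to the iminium carbon and expels dimethylamine (N1–C5) to give azadiene 11. NaH removes the proton between nitrogen and ester, and the resulting 2-azapentadienyl anion closes through its carbon onto the chlorine-bearing carbon (C2–C3); loss of chloride and a proton shift aromatise the ring. The closest known reaction type is the synthesis of 3,4-diarylpyrrole-2-carboxylates from 3-chloropropeniminium salts or beta-chloroenals and glycine esters with NaH in DMF. The pyrrole closes in a formally 5-endo-trig mode that is better described as an allowed six-electron 1,5-electrocyclisation followed by elimination, and no stereocentre is formed. The step needs regioselectivity (nitrogen at the CH, carbon at the former ketone carbon), secured because the amine exchanges at the unhindered iminium carbon and only the other terminus carries a leaving group, and it needs the sulfonamides to survive, which the absence of alkoxide secures. Chloride was chosen over the free ketone because methoxide would cleave the tosyl group of the 3-acylindole and the indolide so formed would switch off the carbonyl.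

**Step 6**
Reactants: 12 methyl 3,4-bis(1-tosylindol-3-yl)-1H-pyrrole-2-carboxylate
Product: 13 methyl 5-acetyl-3,4-bis(1-tosylindol-3-yl)-1H-pyrrole-2-carboxylate
Conditions: AcCl, AlCl3, CH2Cl2, 0 °C → rt
Reagents that add atoms: acetyl chloride, CC(=O)Cl
Why: Friedel–Crafts acylation should go to C5, the only unsubstituted pyrrole carbon and an alpha position, while the N-tosylindoles are deactivated and have no free C3.

**Step 7**
Reactants: 13 methyl 5-acetyl-3,4-bis(1-tosylindol-3-yl)-1H-pyrrole-2-carboxylate
Product: 14 methyl 5-acetyl-3,4-bis(1H-indol-3-yl)-1H-pyrrole-2-carboxylate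
Conditions: Cs2CO3, THF/MeOH (2:1), rt → 50 °C
Reagents that add atoms: none
Why: carbonate-mediated methanolysis of indole N-sulfonamides (indolide as leaving group) should free both indoles; ester exchange in methanol is degenerate, and the acidic pyrrole N–H is deprotonated first, which shields the ester and the acetyl group.

**Compound list**

1 | indole | c1ccc2[nH]ccc2c1 | starting material
2 | 1-tosylindole | Cc1ccc(cc1)S(=O)(=O)n1ccc2ccccc12 | intermediate
3 | indole-3-acetic acid | O=C(O)Cc1c[nH]c2ccccc12 | starting material
4 | 2-(1-tosylindol-3-yl)acetic acid | O=C(O)Cc1cn(S(=O)(=O)c2ccc(C)cc2)c2ccccc12 | intermediate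
5 | 2-(1-tosylindol-3-yl)acetyl chloride | O=C(Cl)Cc1cn(S(=O)(=O)c2ccc(C)cc2)c2ccccc12 | intermediate (not isolated)
6 | 1,2-bis(1-tosylindol-3-yl)ethanone | O=C(Cc1cn(S(=O)(=O)c2ccc(C)cc2)c2ccccc12)c1cn(S(=O)(=O)c2ccc(C)cc2)c2ccccc12 | intermediate
7 | N,N-dimethylformamide dimethyl acetal | COC(OC)N(C)C | starting material
8 | (E)-3-(dimethylamino)-1,2-bis(1-tosylindol-3-yl)prop-2-en-1-one | O=C(c1cn(S(=O)(=O)c2ccc(C)cc2)c2ccccc12)/C(c1cn(S(=O)(=O)c2ccc(C)cc2)c2ccccc12)=C/N(C)C | intermediate
9 | glycine methyl ester hydrochloride | COC(=O)CN.Cl | starting material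
10 | N-[3-chloro-2,3-bis(1-tosylindol-3-yl)prop-2-enylidene]-N-methylmethanaminium dichlorophosphate (geometry not assigned) | C[N+](C)=CC(c1cn(S(=O)(=O)c2ccc(C)cc2)c2ccccc12)=C(Cl)c1cn(S(=O)(=O)c2ccc(C)cc2)c2ccccc12.[O-]P(=O)(Cl)Cl | intermediate (not isolated)
11 | methyl N-[3-chloro-2,3-bis(1-tosylindol-3-yl)prop-2-enylidene]glycinate (geometry not assigned) | COC(=O)CN=CC(c1cn(S(=O)(=O)c2ccc(C)cc2)c2ccccc12)=C(Cl)c1cn(S(=O)(=O)c2ccc(C)cc2)c2ccccc12 | intermediate (not isolated)
12 | methyl 3,4-bis(1-tosylindol-3-yl)-1H-pyrrole-2-carboxylate | COC(=O)c1[nH]cc(-c2cn(S(=O)(=O)c3ccc(C)cc3)c3ccccc23)c1-c1cn(S(=O)(=O)c2ccc(C)cc2)c2ccccc12 | intermediate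
13 | methyl 5-acetyl-3,4-bis(1-tosylindol-3-yl)-1H-pyrrole-2-carboxylate | COC(=O)c1[nH]c(C(C)=O)c(-c2cn(S(=O)(=O)c3ccc(C)cc3)c3ccccc23)c1-c1cn(S(=O)(=O)c2ccc(C)cc2)c2ccccc12 | intermediate
14 | methyl 5-acetyl-3,4-bis(1H-indol-3-yl)-1H-pyrrole-2-carboxylate | COC(=O)c1[nH]c(C(C)=O)c(-c2c[nH]c3ccccc23)c1-c1c[nH]c2ccccc12 | target

**Step count**

Total steps: 7. Longest linear sequence: 6 steps (3 → 4 → 6 → 8 → 12 → 13 → 14, steps 2 to 7); step 1 is the convergent branch.

**Steps most likely to fail**

Step 5. The sulfonamides may be cleaved by the hot NaH/DMF medium, the iminium salt may hydrolyse back before amine exchange, or ring closure of the azadiene may stall. The fallback sets out from 8 and comes back at 12. The salt 10 made with POCl3 is hydrolysed with aqueous NaOAc in THF to the neutral, isolable beta-chloroenal 3-chloro-2,3-bis(1-tosylindol-3-yl)prop-2-enal F1. F1 is then condensed with 9 and K2CO3 in DMF at 60 °C, where imine formation to 11 and closure with loss of chloride should follow without hydride or alkoxide.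

Step 3. The arylacetyl cation may lose carbon monoxide under AlCl3 to an indol-3-ylmethyl cation that alkylates instead of acylating, and attack on the deactivated 1-tosylindole may be slow. The fallback sets out from 5 (made from 4 as before) and indole 1 and comes back at 6. Unprotected indole, a much better nucleophile, is acylated at C3 with Et2AlCl in CH2Cl2 at 0 °C to 1-(1H-indol-3-yl)-2-(1-tosylindol-3-yl)ethanone F2. The acidic N–H of this 3-acylindole is then tosylated with TsCl, Et3N and catalytic DMAP in CH2Cl2.

Step 6. Acylation may be sluggish at a pyrrole carbon deactivated by the ester and flanked by a bulky indolyl group, and competing attack on the benzenoid rings of the tosylindoles or on the pyrrole nitrogen may occur. The fallback sets out from 12 and comes back at 13. Bromination with N-bromosuccinimide in THF at −78 → 0 °C should give methyl 5-bromo-3,4-bis(1-tosylindol-3-yl)-1H-pyrrole-2-carboxylate F3. Stille coupling with tributyl(1-ethoxyvinyl)stannane and Pd(PPh3)4 in toluene at 100 °C should give methyl 5-(1-ethoxyvinyl)-3,4-bis(1-tosylindol-3-yl)-1H-pyrrole-2-carboxylate F4. Dilute aqueous HCl in THF then hydrolyses the enol ether to the acetyl group.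

**Further compounds**

F1 | step 5 | 3-chloro-2,3-bis(1-tosylindol-3-yl)prop-2-enal (geometry not assigned) | O=CC(c1cn(S(=O)(=O)c2ccc(C)cc2)c2ccccc12)=C(Cl)c1cn(S(=O)(=O)c2ccc(C)cc2)c2ccccc12
F2 | step 3 | 1-(1H-indol-3-yl)-2-(1-tosylindol-3-yl)ethanone | O=C(Cc1cn(S(=O)(=O)c2ccc(C)cc2)c2ccccc12)c1c[nH]c2ccccc12
F3 | step 6 | methyl 5-bromo-3,4-bis(1-tosylindol-3-yl)-1H-pyrrole-2-carboxylate | COC(=O)c1[nH]c(Br)c(-c2cn(S(=O)(=O)c3ccc(C)cc3)c3ccccc23)c1-c1cn(S(=O)(=O)c2ccc(C)cc2)c2ccccc12
F4 | step 6 | methyl 5-(1-ethoxyvinyl)-3,4-bis(1-tosylindol-3-yl)-1H-pyrrole-2-carboxylate | COC(=O)c1[nH]c(C(=C)OCC)c(-c2cn(S(=O)(=O)c3ccc(C)cc3)c3ccccc23)c1-c1cn(S(=O)(=O)c2ccc(C)cc2)c2ccccc12
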